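Everything rests on cutting lactone ring B at two bonds, O2–C3 and C4–C4a. The segment C4a–C4–C3–O2 is the 1,2-carbo-oxygenation pattern of a terminal alkene, and the saturated C1'–C2' pair beside C3 can hide the second alkene of a 1,3-diene; this is the feature exploited. In one operation a chiral zerovalent palladium catalyst joins 2-iodo-4,6-dimethoxybenzoic acid and (E)-penta-1,3-diene: arylpalladation makes C4–C4a, then the ortho-carboxylate oxygen attacks C3 of the allylpalladium, closing ring B and setting C3. The propenyl group left behind serves as handle for cross-metathesis with (S)-undec-1-en-6-ol; hydrogenation and chelation-directed 8-O-demethylation finish.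

Key step: step 3

Remarks before the steps
- Numbering: isochroman-1-one numbering is used (C1 carbonyl, O2, C3, C4, C4a, C5 to C8, C8a), and the side chain is C1' to C11'. Ring A is the arene and ring B the lactone.
- Target: it is read as (3R,6'S).
- Assumption: the sense of induction of the phosphoramidite ligand L* in step 3 cannot be predicted safely for a carboxylate-terminated annulation. The ligand enantiomer that leads to (3S)-7 is therefore fixed in a trial run; both enantiomers are available.
- Descriptor at C3: it changes from S (7, 13) to R (14, 15, 16) only because saturation reverses the CIP ranking of C1' and C4. The spatial arrangement stays the same.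
- salen = dianion of N,N'-bis(3,5-di-tert-butylsalicylidene)cyclohexane-1,2-diamine.

Step 1
Reactants: 1 1-iodo-3,5-dimethoxybenzene
Product: 3 2-iodo-4,6-dimethoxybenzaldehyde, via iminium chloride 2 (not isolated)
Conditions: POCl3 (2 equiv), DMF, 0 to 90 °C; then ice-water
Reagents that add atoms: N,N-dimethylformamide CN(C)C=O; water O
Why: Vilsmeier–Haack formylation, in which the chloroiminium ion attacks the position para to one methoxy group and ortho to the other (next to iodine), a site less crowded than the one between the two methoxy groups, and water then hydrolyses iminium salt 2 to the aldehyde; no stereocentre is formed.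

Step 2
Reactants: 3 2-iodo-4,6-dimethoxybenzaldehyde
Product: 4 2-iodo-4,6-dimethoxybenzoic acid
Conditions: NaClO2, NaH2PO4, 2-methyl-2-butene, t-BuOH/H2O, rt
Reagents that add atoms: sodium chlorite [Na+].[O-]Cl=O
Why: Pinnick oxidation, in which chlorous acid adds to the aldehyde and fragments to the acid while 2-methyl-2-butene traps the hypochlorous acid released, so that the electron-rich ring A and the C–I bond should stay untouched.

Step 3
Reactants: 4 2-iodo-4,6-dimethoxybenzoic acid; 5 (E)-penta-1,3-diene
Product: 7 (3S)-6,8-dimethoxy-3-[(E)-prop-1-enyl]isochroman-1-one, via potassium carboxylate 6 (not isolated)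
Conditions: Pd2(dba)3·CHCl3 (2.5 mol %), L* = BINOL-derived phosphoramidite of bis(1-phenylethyl)amine (6 mol %; diastereomer with the axis unlike both amine stereocentres, as the enantiomer that leads to the 3S lactone), K2CO3 (2 equiv), n-Bu4NCl (1 equiv), 5 (4 equiv, isomerically pure E), 1,4-dioxane, 70 °C, sealed tube
Reagents that add atoms: none
Why: Zerovalent palladium inserts into the C–I bond of carboxylate 6, the CH2=CH end of 5 undergoes syn migratory insertion with the aryl group going to the unsubstituted carbon (C4–C4a bond), and the syn,syn-η3-allylpalladium spanning C3–C1'–C2' is attacked at C3 by the ortho-carboxylate oxygen, which forms O2–C3 and gives back zerovalent palladium. The closest known reaction type is the Larock heteroannulation of 1,3-dienes by ortho-iodobenzoic acids, run here in the enantioselective Heck/Tsuji–Trost mode known with chiral phosphoramidite ligands for ortho-iodoanilines, ortho-halophenols and ortho-iodobenzyl alcohols. Ring B, the only ring closed, forms by 6-exo attack on the allyl terminus with C1'=C2' staying outside the ring, whereas attack at C2' would need an eight-membered ring. The new stereocentre C3 is controlled by the chiral ligand, which selects the face of the vinyl group during insertion, and this choice is passed on stereospecifically by outer-sphere attack anti to palladium, chloride from n-Bu4NCl keeping the carboxylate off the metal so that syn delivery should not compete. The step needs insertion at the terminal and not the internal alkene (secured by the greater hindrance of the methyl-substituted E alkene), ring closure faster than β-hydride elimination (secured by the carboxylate held next to C3) and a configurationally stable product (secured by the 1,3-disubstituted allyl unit, since re-ionisation of allylic lactone 7 returns the same allyl complex, which a butadiene-derived allyl would not guarantee). The two methyl ethers keep ring A free of acidic or chelating sites, and 7 can be enriched by recrystallisation before it meets the second stereocentre.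

Step 4
Reactants: 8 rac-2-pentyloxirane
Product: 9 (S)-2-pentyloxirane
Conditions: (S,S)-Co(salen)(OAc) (0.5 mol %), H2O (0.55 equiv), neat, 0 °C to rt; distillation
Reagents that add atoms: none
Why: Jacobsen hydrolytic kinetic resolution, in which the (S,S)-configured trivalent cobalt salen catalyst hydrolyses the (R)-epoxide selectively so that (S)-9 is left and distilled from the diol, which fixes the future C6' stereocentre.

Step 5
Reactants: 9 (S)-2-pentyloxirane; 10 but-3-enylmagnesium bromide
Product: 12 (S)-undec-1-en-6-ol, via magnesium alkoxide 11 (not isolated)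
Conditions: 10 (1.3 equiv), CuI (10 mol %), THF, −30 to 0 °C; then aq NH4Cl
Reagents that add atoms: none
Why: Copper-catalysed Grignard opening of a terminal epoxide by SN2 attack at the unsubstituted carbon, which leaves the C–O stereocentre untouched.

Step 6
Reactants: 7 (3S)-6,8-dimethoxy-3-[(E)-prop-1-enyl]isochroman-1-one; 12 (S)-undec-1-en-6-ol
Product: 14 (3R)-3-[(6S)-6-hydroxyundecyl]-6,8-dimethoxyisochroman-1-one, via alkenyl lactone 13 (not isolated)
Conditions: 12 (2 equiv), second-generation Hoveyda–Grubbs catalyst RuCl2(H2IMes)(=CH-C6H4-2-OiPr) (5 mol %), CH2Cl2, 40 °C; then PtO2 (5 mol %), H2 (1 atm), rt, same flask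
Reagents that add atoms: none
Why: Olefin cross-metathesis followed by catalytic hydrogenation in one flask, in which the unhindered terminal alkene of 12 loads the ruthenium carbene, this carbene exchanges with the propenyl group of 7 under loss of volatile propene, and platinum (less prone than palladium to cleave the allylic C3–O2 bond) then saturates C1'=C2' of 13 without touching C3 or C6'.

Step 7
Reactants: 14 (3R)-3-[(6S)-6-hydroxyundecyl]-6,8-dimethoxyisochroman-1-one
Product: 16 (3R)-8-hydroxy-3-[(6S)-6-hydroxyundecyl]-6-methoxyisochroman-1-one (target), via dichloroboryl derivative 15 (not isolated)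
Conditions: BCl3 (3 equiv), CH2Cl2, −78 to 0 °C; then H2O
Reagents that add atoms: none
Why: Chelation-directed aryl methyl ether cleavage, in which BCl3 bound between the C1 carbonyl and the peri 8-methoxy oxygen lets chloride remove only that methyl group, the 6-methoxy group lacks this activation, the borate formed at the C6' hydroxyl is hydrolysed on work-up, and no stereocentre is touched.

Compound list
1 | 1-iodo-3,5-dimethoxybenzene | COc1cc(I)cc(OC)c1 | starting material
2 | (2-iodo-4,6-dimethoxybenzylidene)dimethyliminium chloride | COc1cc(I)c(C=[N+](C)C)c(OC)c1.[Cl-] | intermediate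
3 | 2-iodo-4,6-dimethoxybenzaldehyde | COc1cc(I)c(C=O)c(OC)c1 | intermediate
4 | 2-iodo-4,6-dimethoxybenzoic acid | COc1cc(I)c(C(=O)O)c(OC)c1 | intermediate
5 | (E)-penta-1,3-diene (trans-piperylene) | C/C=C/C=C | starting material
6 | potassium 2-iodo-4,6-dimethoxybenzoate | COc1cc(I)c(C(=O)[O-])c(OC)c1.[K+] | intermediate
7 | (3S)-6,8-dimethoxy-3-[(E)-prop-1-enyl]isochroman-1-one | C/C=C/[C@@H]1Cc2cc(OC)cc(OC)c2C(=O)O1 | intermediate
8 | rac-2-pentyloxirane (1,2-epoxyheptane) | CCCCCC1CO1 | starting material
9 | (S)-2-pentyloxirane | CCCCC[C@H]1CO1 | intermediate
10 | but-3-enylmagnesium bromide (THF solution) | C=CCC[Mg]Br | starting material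
11 | bromomagnesium (S)-undec-1-en-6-olate | CCCCC[C@H](O[Mg]Br)CCCC=C | intermediate
12 | (S)-undec-1-en-6-ol | CCCCC[C@H](O)CCCC=C | intermediate
13 | (3S)-3-[(1E,6S)-6-hydroxyundec-1-enyl]-6,8-dimethoxyisochroman-1-one | CCCCC[C@H](O)CCC/C=C/[C@@H]1Cc2cc(OC)cc(OC)c2C(=O)O1 | intermediate
14 | (3R)-3-[(6S)-6-hydroxyundecyl]-6,8-dimethoxyisochroman-1-one | CCCCC[C@H](O)CCCCC[C@@H]1Cc2cc(OC)cc(OC)c2C(=O)O1 | intermediate
15 | (3R,6'S)-8,6'-bis-O-(dichloroboryl) derivative of the target | CCCCC[C@H](OB(Cl)Cl)CCCCC[C@@H]1Cc2cc(OC)cc(OB(Cl)Cl)c2C(=O)O1 | intermediate
16 | (3R)-8-hydroxy-3-[(6S)-6-hydroxyundecyl]-6-methoxyisochroman-1-one | CCCCC[C@H](O)CCCCC[C@@H]1Cc2cc(OC)cc(O)c2C(=O)O1 | target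

Total step count: 7. Longest linear sequence: 5 steps (1, 2, 3, 6, 7). The side-chain branch (4, 5) joins at step 6.

Steps most likely to fail

**Step 3.**
- What may go wrong: weak facial discrimination in the migratory insertion; leakage through inner-sphere delivery of the carboxylate; slow erosion of configuration by repeated ionisation of the allylic lactone; protodecarboxylation of the crowded benzoate.
- Fallback: the nucleophile is changed from carboxylate to a benzylic alcohol, and the oxidation level at C1 is adjusted afterwards. It sets out from aldehyde 3. NaBH4 in MeOH should give (2-iodo-4,6-dimethoxyphenyl)methanol F1. The enantioselective palladium/phosphoramidite heteroannulation of F1 with diene 5, the mode established for ortho-iodobenzyl alcohols, should give (3S)-6,8-dimethoxy-3-[(E)-prop-1-enyl]isochromane F2. This again closes O2–C3, but as an allyl ether that is not re-ionised. DDQ in wet CH2Cl2 should oxidise the doubly activated C1 position to (3S)-6,8-dimethoxy-3-[(E)-prop-1-enyl]isochroman-1-ol F3. Dess–Martin periodinane should take this lactol to lactone 7, where the route is rejoined.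

**Step 6.**
- What may go wrong: the propenyl group is a 1,2-disubstituted alkene next to the branched C3 and may enter metathesis too slowly, so that self-metathesis of 12 consumes the catalyst. Ruthenium hydrides formed under hydrogen may also shift C1'=C2' towards C3 before saturation, which would erode the C3 configuration.
- Fallback: the fragment union is handed over to the annulation itself, so that no ruthenium meets the allylic lactone. It sets out from 12 and 4. NaH and BnBr should give (S)-6-(benzyloxy)undec-1-ene F4. The ether is needed because a free C6' hydroxyl could attack C2' of the allylpalladium and form a tetrahydropyran. Cross-metathesis of this unhindered terminal alkene with crotonaldehyde should give (2E,7S)-7-(benzyloxy)dodec-2-enal F5. Wittig methylenation with Ph3P=CH2 should give (6S,10E)-6-(benzyloxy)trideca-10,12-diene F6. Annulation of F6 with acid 4 under the conditions of step 3 should give (3S)-3-[(1E,6S)-6-(benzyloxy)undec-1-enyl]-6,8-dimethoxyisochroman-1-one F7. H2 over Pd/C should saturate the alkene and cleave the benzyl ether in one operation, and the route is rejoined at 14.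

**Step 7.**
- What may go wrong: competing cleavage of the 6-methoxy group, or substitution or elimination at the boron-activated C6' carbinol.
- Fallback: the ether cleavage is moved to the aldehyde stage, where no alcohol is present and only one methoxy group sits next to the carbonyl. It sets out from aldehyde 3. BCl3 in CH2Cl2 should give 2-hydroxy-6-iodo-4-methoxybenzaldehyde F8. Pinnick oxidation should give 2-hydroxy-6-iodo-4-methoxybenzoic acid F9. Annulation with 5 as in step 3, with one further equivalent of base, should give (3S)-8-hydroxy-6-methoxy-3-[(E)-prop-1-enyl]isochroman-1-one F10. The one-flask cross-metathesis and hydrogenation with 12 should pass through (3S)-8-hydroxy-3-[(1E,6S)-6-hydroxyundec-1-enyl]-6-methoxyisochroman-1-one F11 and come back to the route at target 16.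

Further compounds
F1 | step 3 | (2-iodo-4,6-dimethoxyphenyl)methanol | COc1cc(I)c(CO)c(OC)c1
F2 | step 3 | (3S)-6,8-dimethoxy-3-[(E)-prop-1-enyl]isochromane | C/C=C/[C@@H]1Cc2cc(OC)cc(OC)c2CO1
F3 | step 3 | (3S)-6,8-dimethoxy-3-[(E)-prop-1-enyl]isochroman-1-ol (C1 epimers) | C/C=C/[C@@H]1Cc2cc(OC)cc(OC)c2C(O)O1
F4 | step 6 | (S)-6-(benzyloxy)undec-1-ene | CCCCC[C@H](OCc1ccccc1)CCCC=C
F5 | step 6 | (2E,7S)-7-(benzyloxy)dodec-2-enal | CCCCC[C@H](OCc1ccccc1)CCC/C=C/C=O
F6 | step 6 | (6S,10E)-6-(benzyloxy)trideca-10,12-diene | CCCCC[C@H](OCc1ccccc1)CCC/C=C/C=C
F7 | step 6 | (3S)-3-[(1E,6S)-6-(benzyloxy)undec-1-enyl]-6,8-dimethoxyisochroman-1-one | CCCCC[C@H](OCc1ccccc1)CCC/C=C/[C@@H]1Cc2cc(OC)cc(OC)c2C(=O)O1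
F8 | step 7 | 2-hydroxy-6-iodo-4-methoxybenzaldehyde | COc1cc(O)c(C=O)c(I)c1
F9 | step 7 | 2-hydroxy-6-iodo-4-methoxybenzoic acid | COc1cc(O)c(C(=O)O)c(I)c1
F10 | step 7 | (3S)-8-hydroxy-6-methoxy-3-[(E)-prop-1-enyl]isochroman-1-one | C/C=C/[C@@H]1Cc2cc(OC)cc(O)c2C(=O)O1
F11 | step 7 | (3S)-8-hydroxy-3-[(1E,6S)-6-hydroxyundec-1-enyl]-6-methoxyisochroman-1-one | CCCCC[C@H](O)CCC/C=C/[C@@H]1Cc2cc(OC)cc(O)c2C(=O)O1
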